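**Plan**

- Retrosynthesis: unmask the three phenols and the methyl ketone, remove the two aryl CHO groups, read the ring C=O as a hydrated ring alkene, cut the benzylic carbon from the isobutyl CH2 and from the arene (back to an aldehyde, then an ester), and finally cut both exocyclic bonds of the cyclopropane.
- Enabling feature: the three-membered ring is a CMe2 carbon flanked by two cis CH carbons, one bonded to the CH2 of the 3-oxobutyl chain and the other to the α-carbon of the cyclopentanone. This is the imprint of a syn addition of chain and ring across the C=C of 3,3-dimethylcyclopropene.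
- Forward: the cyclopropane is made first (steps 1–3), and the ketal-protected chain and the preformed cyclopentene are attached to it in one flask (step 8, no ring closed). The ester is then grown into the aryl(isobutyl)methyl arm (steps 9–13), the ring alkene becomes the ketone (steps 14 and 16), and the arene is formylated (step 15) and unmasked (step 17).
- Stereochemistry: the quaternary carbon comes from an auxiliary-controlled enamine methylation (step 6), and both cyclopropane CH centers from ligand-controlled syn carbometalation with stereoretentive coupling (step 8). The benzylic carbon comes from Felkin–Anh-type capture of a benzylic cation (step 12), and the ketone α-carbon from thermodynamic equilibration (step 16).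

Key step: step 8

Assumption: the sense of induction in steps 6 and 8 is taken as written (D-valine tert-butyl ester with HMPA; the (R,S_p) ligand); if a test run shows the opposite sense, the enantiomeric auxiliary or ligand is used and nothing else changes.

**Route**

Step 1
Reactants: 1 2-methylpropene
Product: 2 1,1-dibromo-2,2-dimethylcyclopropane
Conditions: CHBr3, KOt-Bu, pentane, −20 °C → rt
Reagents that add atoms: bromoform, BrC(Br)Br
Why: α-Elimination of HBr from bromoform gives dibromocarbene, which adds to the electron-rich 1,1-disubstituted alkene in a concerted [2+1] cycloaddition (dihalocarbene cyclopropanation), and no stereocenter is formed.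

Step 2
Reactants: 2 1,1-dibromo-2,2-dimethylcyclopropane
Product: 3 1-bromo-2,2-dimethylcyclopropane (racemic)
Conditions: n-Bu3SnH (1.0 equiv), neat, 35–40 °C; distillation
Reagents that add atoms: none
Why: Radical-chain hydrodebromination with one equivalent of the tin hydride should stop at the monobromide of the gem-dibromocyclopropane, and the stereocenter of the racemic product is destroyed in step 3.

Step 3
Reactants: 3 1-bromo-2,2-dimethylcyclopropane
Product: 4 3,3-dimethylcyclopropene
Conditions: KOt-Bu, DMSO, rt → 50 °C; product swept with N2 into a −78 °C trap and kept as a cold t-BuOMe solution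
Reagents that add atoms: none
Why: Base-induced 1,2-dehydrobromination gives the volatile cyclopropene, which leaves the basic medium as it forms and cannot isomerise to a methylenecyclopropane because its sp3 ring carbon carries no hydrogen.

Step 4
Reactants: 5 2-(2-bromoethyl)-2-methyl-1,3-dioxolane
Product: 6 [2-(2-methyl-1,3-dioxolan-2-yl)ethyl]magnesium bromide
Conditions: Mg turnings, THF, 20–25 °C
Reagents that add atoms: magnesium, [Mg]
Why: Oxidative insertion of magnesium into the primary C–Br bond (Grignard formation), the ketal being inert to its own organomagnesium function below about 30 °C.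

Step 5
Reactants: 7 methyl 2-oxocyclopentane-1-carboxylate
Product: 8 enamino ester of 7 with D-valine tert-butyl ester
Conditions: D-valine tert-butyl ester, BF3·OEt2 (cat.), toluene, reflux, Dean–Stark trap
Reagents that add atoms: D-valine tert-butyl ester, CC(C)[C@@H](N)C(=O)OC(C)(C)C
Why: Acid-catalysed condensation of the ketone of the β-keto ester with the primary amine gives the conjugated, hydrogen-bonded enamino ester with azeotropic removal of water, and the valine stereocenter is carried in unchanged.

Step 6
Reactants: 8 enamino ester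
Product: 11 methyl (1S)-1-methyl-2-oxocyclopentane-1-carboxylate, via lithioenamine 9 (not isolated), via methylated imine 10 (not isolated)
Conditions: LiN(i-Pr)2, toluene, −78 °C; HMPA (1 equiv), MeI, −78 → −40 °C; then 1 M aq HCl, rt
Reagents that add atoms: iodomethane, CI; water, O
Why: Auxiliary-controlled alkylation of a chiral lithioenamine, in which lithium is chelated between nitrogen and the valine ester carbonyl and the auxiliary, with HMPA present, favours one face so that methyl iodide creates the quaternary (S) center, followed by hydrolysis of the imine to the ketone and the recoverable amino ester.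

Step 7
Reactants: 11 methyl (1S)-1-methyl-2-oxocyclopentane-1-carboxylate
Product: 13 methyl (1S)-1-methyl-2-(trifluoromethanesulfonyloxy)cyclopent-2-ene-1-carboxylate, via potassium enolate 12 (not isolated)
Conditions: KN(SiMe3)2, THF, −78 °C; PhNTf2, −78 → 0 °C
Reagents that add atoms: N-phenylbis(trifluoromethanesulfonimide), O=S(=O)(N(c1ccccc1)S(=O)(=O)C(F)(F)F)C(F)(F)F
Why: The ketone can enolise only toward its CH2 side because the other α-carbon is quaternary, so deprotonation and O-sulfonylation (enol triflate formation) should give a single regioisomer without touching the stereocenter.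

Step 8
Reactants: 4 3,3-dimethylcyclopropene; 6 [2-(2-methyl-1,3-dioxolan-2-yl)ethyl]magnesium bromide; 13 enol triflate
Product: 16 methyl (1S)-2-{(1S,3R)-2,2-dimethyl-3-[2-(2-methyl-1,3-dioxolan-2-yl)ethyl]cyclopropyl}-1-methylcyclopent-2-ene-1-carboxylate (cis-cyclopropane), via cyclopropylmagnesium bromide 14 (not isolated), via cyclopropylzinc bromide 15 (not isolated)
Conditions: 4 (1.5 equiv), CuI (5 mol%), (R)-1-[(S_p)-2-(diphenylphosphino)ferrocenyl]ethyldicyclohexylphosphine (6 mol%), t-BuOMe, −30 °C, slow addition of 6 (1.3 equiv), → 0 °C; N2 purge; ZnBr2 (1.4 equiv), THF, 0 °C; then 13 (1.0 equiv), Pd(OAc)2 (5 mol%), 2-dicyclohexylphosphino-2′,6′-dimethoxybiphenyl (10 mol%), 45 °C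
Reagents that add atoms: none
Why: A chiral monovalent copper–bisphosphine alkyl formed from 6 and CuI adds its alkyl group and copper syn across the strained double bond of 4, and copper-to-magnesium exchange releases the cis-cyclopropylmagnesium 14 and returns the catalyst; ZnBr2 converts 14 with retention into 15, which enters a Negishi cycle (oxidative addition of zerovalent palladium, generated in the flask from the divalent palladium salt Pd(OAc)2 and the biaryl phosphine, into the C–OTf bond of 13, then transmetalation and reductive elimination with retention at the cyclopropyl carbon). The closest known reaction type is the copper-catalysed enantioselective carbomagnesiation of 3,3-disubstituted cyclopropenes with capture of the configurationally stable cyclopropylmetal by cross-coupling. No ring is closed: both rings arrive preformed, and the two new bonds are the chain CH2–cyclopropane bond and the cyclopropane–cyclopentene bond. Of the two new stereocenters, the cis relationship follows from syn carbometalation and stereoretentive transmetalation and coupling, and the absolute configuration from the chiral ligand, which decides which of the two enantiotopic faces of an alkene carbon of 4 receives the alkyl group; the quaternary (S) center of 13 is not touched. The step needs the primary Grignard reagent to be consumed before palladium is added (secured by a small excess of 4, whose surplus is purged as a gas) and needs the ester to survive (secured by the zinc transmetalation); any minor cyclopropyl enantiomer ends up as a diastereomer of 16 that chromatography should remove.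

Step 9
Reactants: 16 cyclopentene ester
Product: 17 the corresponding primary alcohol (CO2Me → CH2OH)
Conditions: LiAlH4, Et2O, 0 °C → rt
Reagents that add atoms: none
Why: Hydride reduction of the hindered ester to the neopentyl-type primary alcohol (LiAlH4 reduction), to which the trisubstituted alkene, the cyclopropane and the ketal are inert.

Step 10
Reactants: 17 primary alcohol
Product: 18 the corresponding aldehyde (CH2OH → CHO)
Conditions: Dess–Martin periodinane, NaHCO3, CH2Cl2, 0 °C → rt
Reagents that add atoms: none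
Why: Buffered Dess–Martin oxidation gives the aldehyde without acid that could open the ketal, and the aldehyde has no α-hydrogen and so can neither epimerise nor move into conjugation.

Step 11
Reactants: 18 aldehyde; 19 1,3,5-trimethoxybenzene
Product: 21 aryl carbinol (CHO → CH(OH)-2,4,6-trimethoxyphenyl, both carbinol epimers), via 2,4,6-trimethoxyphenyllithium 20 (not isolated)
Conditions: 19, n-BuLi, THF, 0 °C → rt; then 18, −78 → 0 °C; aq NH4Cl
Reagents that add atoms: none
Why: Directed ortho-lithiation of the arene between two methoxy groups and 1,2-addition of the aryllithium to the non-enolisable aldehyde, the carbinol center forming without control, which does not matter because it is ionised in step 12.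

Step 12
Reactants: 21 aryl carbinol
Product: 22 2-[(1S)-1-(cyclopentenyl)-3-methylbut-3-en-1-yl]-1,3,5-trimethoxybenzene (OH replaced by 2-methylallyl, (S) at the benzylic carbon)
Conditions: methallyltrimethylsilane (3 equiv), BF3·OEt2 (0.3 equiv), CH2Cl2, −78 °C
Reagents that add atoms: (2-methylallyl)trimethylsilane, CC(=C)C[Si](C)(C)C
Why: BF3·OEt2 ionises either carbinol epimer to the same 2,4,6-trimethoxybenzyl cation (the symmetrical aryl group leaves no cation geometry to control), which the allylsilane should capture in a Hosomi–Sakurai-type SN1 alkylation faster than the dioxolane is activated at −78 °C, and attack anti to the cyclopropyl-bearing vinyl arm of the quaternary carbon, with the methyl group and not the ring CH2 beside the incoming nucleophile (Felkin–Anh-type arrangement), is expected to set the (S) benzylic center.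

Step 13
Reactants: 22 methallyl compound
Product: 23 the isobutyl compound (side-chain C=C saturated)
Conditions: H2 (1 atm), RhCl(PPh3)3 (5 mol%), toluene/EtOH, rt
Reagents that add atoms: none
Why: Homogeneous hydrogenation with RhCl(PPh3)3 saturates the unhindered 1,1-disubstituted alkene and is expected to leave the trisubstituted ring alkene, which is flanked by the quaternary carbon and the cyclopropane, and the cyclopropane itself untouched.

Step 14
Reactants: 23 isobutyl compound
Product: 25 (1S,2S,3R)-cyclopentanol (OH on the former alkene CH, cis to the ring methyl; cyclopropyl trans to the ring methyl), via alkylborane 24 (not isolated)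
Conditions: BH3·THF, THF, 0 °C → rt; then 3 M aq NaOH, 30% H2O2, 0 °C → rt
Reagents that add atoms: hydrogen peroxide, OO
Why: Brown hydroboration–oxidation places boron on the ring CH carbon and hydrogen on the cyclopropyl-bearing carbon in a syn addition, expected from the face of the ring methyl group and away from the 1-aryl-3-methylbutyl arm, and stereoretentive C–B oxidation gives the alcohol; both new centers are provisional because the carbinol is oxidised and the adjacent CH equilibrated in step 16.

Step 15
Reactants: 25 cyclopentanol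
Product: 29 the 3,5-diformyl-2,4,6-trimethoxyphenyl cyclopentanol, via dilithio alkoxide 26 (not isolated), via amino alkoxide 27 (not isolated), via lithiated amino alkoxide 28 (not isolated)
Conditions: n-BuLi (2.2 equiv), TMEDA, THF, 0 °C; DMF (1.0 equiv), −78 → 0 °C; n-BuLi (1.5 equiv), 0 °C; DMF (excess), −78 °C → rt; aq NH4Cl
Reagents that add atoms: N,N-dimethylformamide, CN(C)C=O
Why: Directed ortho-metalation, in which n-BuLi first forms the alkoxide and then removes an aryl hydrogen flanked by two methoxy groups, DMF traps the aryllithium as a lithium α-amino alkoxide that masks the first formyl group (in situ protection) while the second flanked hydrogen is lithiated and formylated, and aqueous work-up releases both aldehydes without affecting any stereocenter.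

Step 16
Reactants: 29 diformyl cyclopentanol
Product: 31 the (1R,2R)-cyclopentanone with the cyclopropyl group cis to the ring methyl, via kinetic 2-epi ketone 30 (not isolated)
Conditions: Dess–Martin periodinane, NaHCO3, CH2Cl2, rt; then DBU (0.3 equiv), toluene, 40 °C
Reagents that add atoms: none
Why: Dess–Martin oxidation gives the cyclopentanone, and base-mediated enolisation then equilibrates its α-carbon so that the cyclopropyl group sits trans to the bulky 1-aryl-3-methylbutyl arm and cis to the ring methyl, the arrangement expected to be thermodynamically preferred and the (R) configuration of the target.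

Step 17
Reactants: 31 trimethoxy diformyl ketone
Product: 33 Macrocarpal N, via triphenol ketal 32 (not isolated)
Conditions: NaSEt (10 equiv), DMF, 110 °C; then 2 M aq HCl, THF, rt
Reagents that add atoms: water, O
Why: Thiolate attacks the methyl groups of the three aryl methyl ethers in SN2 fashion, each being activated by formyl groups ortho or para to it (nucleophilic demethylation with thiolate), under basic conditions that should spare the cyclopropane and the ketal, and mild aqueous acid then hydrolyses the dioxolane to the methyl ketone while the ring-ketone α-carbon stays at its thermodynamic configuration.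

**Compound list**

1 | 2-methylpropene | CC(C)=C | starting material
2 | 1,1-dibromo-2,2-dimethylcyclopropane | CC1(C)CC1(Br)Br | intermediate
3 | 1-bromo-2,2-dimethylcyclopropane (racemic) | CC1(C)CC1Br | intermediate
4 | 3,3-dimethylcyclopropene | CC1(C)C=C1 | intermediate
5 | 2-(2-bromoethyl)-2-methyl-1,3-dioxolane | CC1(CCBr)OCCO1 | starting material
6 | [2-(2-methyl-1,3-dioxolan-2-yl)ethyl]magnesium bromide | CC1(CC[Mg]Br)OCCO1 | intermediate
7 | methyl 2-oxocyclopentane-1-carboxylate | COC(=O)C1CCCC1=O | starting material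
8 | methyl 2-{[(2R)-1-tert-butoxy-3-methyl-1-oxobutan-2-yl]amino}cyclopent-1-ene-1-carboxylate | COC(=O)C1=C(N[C@H](C(C)C)C(=O)OC(C)(C)C)CCC1 | intermediate
9 | N-lithio derivative of 8 (lithioenamine) | COC(=O)C1=C(N([Li])[C@H](C(C)C)C(=O)OC(C)(C)C)CCC1 | intermediate
10 | methyl (1S)-2-{[(2R)-1-tert-butoxy-3-methyl-1-oxobutan-2-yl]imino}-1-methylcyclopentane-1-carboxylate | COC(=O)[C@@]1(C)CCCC1=N[C@H](C(C)C)C(=O)OC(C)(C)C | intermediate
11 | methyl (1S)-1-methyl-2-oxocyclopentane-1-carboxylate | COC(=O)[C@@]1(C)CCCC1=O | intermediate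
12 | potassium (5S)-5-(methoxycarbonyl)-5-methylcyclopent-1-en-1-olate | [K+].[O-]C1=CCC[C@]1(C)C(=O)OC | intermediate
13 | methyl (1S)-1-methyl-2-[(trifluoromethanesulfonyl)oxy]cyclopent-2-ene-1-carboxylate | FC(F)(F)S(=O)(=O)OC1=CCC[C@]1(C)C(=O)OC | intermediate
14 | {(1S,3S)-2,2-dimethyl-3-[2-(2-methyl-1,3-dioxolan-2-yl)ethyl]cyclopropyl}magnesium bromide (cis) | CC1(OCCO1)CC[C@@H]2[C@H]([Mg]Br)C2(C)C | intermediate
15 | {(1S,3S)-2,2-dimethyl-3-[2-(2-methyl-1,3-dioxolan-2-yl)ethyl]cyclopropyl}zinc bromide (cis) | CC1(OCCO1)CC[C@@H]2[C@H]([Zn]Br)C2(C)C | intermediate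
16 | methyl (1S)-2-{(1S,3R)-2,2-dimethyl-3-[2-(2-methyl-1,3-dioxolan-2-yl)ethyl]cyclopropyl}-1-methylcyclopent-2-ene-1-carboxylate | CC3(OCCO3)CC[C@@H]1[C@H](C2=CCC[C@]2(C)C(=O)OC)C1(C)C | intermediate
17 | [(1S)-2-{(1S,3R)-2,2-dimethyl-3-[2-(2-methyl-1,3-dioxolan-2-yl)ethyl]cyclopropyl}-1-methylcyclopent-2-en-1-yl]methanol | CC3(OCCO3)CC[C@@H]1[C@H](C2=CCC[C@]2(C)CO)C1(C)C | intermediate
18 | (1S)-2-{(1S,3R)-2,2-dimethyl-3-[2-(2-methyl-1,3-dioxolan-2-yl)ethyl]cyclopropyl}-1-methylcyclopent-2-ene-1-carbaldehyde | CC3(OCCO3)CC[C@@H]1[C@H](C2=CCC[C@]2(C)C=O)C1(C)C | intermediate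
19 | 1,3,5-trimethoxybenzene | COc1cc(OC)cc(OC)c1 | starting material
20 | (2,4,6-trimethoxyphenyl)lithium | [Li]c1c(OC)cc(OC)cc1OC | intermediate
21 | [(1S)-2-{(1S,3R)-2,2-dimethyl-3-[2-(2-methyl-1,3-dioxolan-2-yl)ethyl]cyclopropyl}-1-methylcyclopent-2-en-1-yl](2,4,6-trimethoxyphenyl)methanol, both carbinol epimers | CC3(OCCO3)CC[C@@H]1[C@H](C2=CCC[C@]2(C)C(O)c2c(OC)cc(OC)cc2OC)C1(C)C | intermediate
22 | 2-[(1S)-1-[(1R)-2-{(1S,3R)-2,2-dimethyl-3-[2-(2-methyl-1,3-dioxolan-2-yl)ethyl]cyclopropyl}-1-methylcyclopent-2-en-1-yl]-3-methylbut-3-en-1-yl]-1,3,5-trimethoxybenzene | CC3(OCCO3)CC[C@@H]1[C@H](C2=CCC[C@]2(C)[C@H](CC(C)=C)c2c(OC)cc(OC)cc2OC)C1(C)C | intermediate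
23 | 2-[(1S)-1-[(1R)-2-{(1S,3R)-2,2-dimethyl-3-[2-(2-methyl-1,3-dioxolan-2-yl)ethyl]cyclopropyl}-1-methylcyclopent-2-en-1-yl]-3-methylbutyl]-1,3,5-trimethoxybenzene | CC3(OCCO3)CC[C@@H]1[C@H](C2=CCC[C@]2(C)[C@H](CC(C)C)c2c(OC)cc(OC)cc2OC)C1(C)C | intermediate
24 | monoalkylborane from 23 (BH2 on the former alkene CH, cis to the ring methyl) | CC3(OCCO3)CC[C@@H]1[C@H]([C@@H]2[C@@H](B)CC[C@]2(C)[C@H](CC(C)C)c2c(OC)cc(OC)cc2OC)C1(C)C | intermediate
25 | (1S,2S,3R)-2-{(1R,3R)-2,2-dimethyl-3-[2-(2-methyl-1,3-dioxolan-2-yl)ethyl]cyclopropyl}-3-methyl-3-[(1S)-3-methyl-1-(2,4,6-trimethoxyphenyl)butyl]cyclopentan-1-ol | CC3(OCCO3)CC[C@@H]1[C@H]([C@@H]2[C@@H](O)CC[C@]2(C)[C@H](CC(C)C)c2c(OC)cc(OC)cc2OC)C1(C)C | intermediate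
26 | lithium alkoxide of 25 lithiated at one free aryl position | CC3(OCCO3)CC[C@@H]1[C@H]([C@@H]2[C@@H](O[Li])CC[C@]2(C)[C@H](CC(C)C)c2c(OC)c([Li])c(OC)cc2OC)C1(C)C | intermediate
27 | lithium alkoxide of 25 carrying one aryl CH(OLi)NMe2 group | CC3(OCCO3)CC[C@@H]1[C@H]([C@@H]2[C@@H](O[Li])CC[C@]2(C)[C@H](CC(C)C)c2c(OC)c(C(O[Li])N(C)C)c(OC)cc2OC)C1(C)C | intermediate
28 | compound 27 lithiated at the remaining aryl position | CC3(OCCO3)CC[C@@H]1[C@H]([C@@H]2[C@@H](O[Li])CC[C@]2(C)[C@H](CC(C)C)c2c(OC)c(C(O[Li])N(C)C)c(OC)c([Li])c2OC)C1(C)C | intermediate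
29 | 5-[(1S)-1-[(1R,2S,3S)-2-{(1R,3R)-2,2-dimethyl-3-[2-(2-methyl-1,3-dioxolan-2-yl)ethyl]cyclopropyl}-3-hydroxy-1-methylcyclopentyl]-3-methylbutyl]-2,4,6-trimethoxybenzene-1,3-dicarbaldehyde | CC3(OCCO3)CC[C@@H]1[C@H]([C@@H]2[C@@H](O)CC[C@]2(C)[C@H](CC(C)C)c2c(OC)c(C=O)c(OC)c(C=O)c2OC)C1(C)C | intermediate
30 | 5-[(1S)-1-[(1R,2S)-2-{(1R,3R)-2,2-dimethyl-3-[2-(2-methyl-1,3-dioxolan-2-yl)ethyl]cyclopropyl}-1-methyl-3-oxocyclopentyl]-3-methylbutyl]-2,4,6-trimethoxybenzene-1,3-dicarbaldehyde | CC3(OCCO3)CC[C@@H]1[C@H]([C@@H]2C(=O)CC[C@]2(C)[C@H](CC(C)C)c2c(OC)c(C=O)c(OC)c(C=O)c2OC)C1(C)C | intermediate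
31 | 5-[(1S)-1-[(1R,2R)-2-{(1R,3R)-2,2-dimethyl-3-[2-(2-methyl-1,3-dioxolan-2-yl)ethyl]cyclopropyl}-1-methyl-3-oxocyclopentyl]-3-methylbutyl]-2,4,6-trimethoxybenzene-1,3-dicarbaldehyde | CC3(OCCO3)CC[C@@H]1[C@H]([C@H]2C(=O)CC[C@]2(C)[C@H](CC(C)C)c2c(OC)c(C=O)c(OC)c(C=O)c2OC)C1(C)C | intermediate
32 | 5-[(1S)-1-[(1R,2R)-2-{(1R,3R)-2,2-dimethyl-3-[2-(2-methyl-1,3-dioxolan-2-yl)ethyl]cyclopropyl}-1-methyl-3-oxocyclopentyl]-3-methylbutyl]-2,4,6-trihydroxybenzene-1,3-dicarbaldehyde | CC3(OCCO3)CC[C@@H]1[C@H]([C@H]2C(=O)CC[C@]2(C)[C@H](CC(C)C)c2c(O)c(C=O)c(O)c(C=O)c2O)C1(C)C | intermediate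
33 | Macrocarpal N, 5-[(1S)-1-[(1R,2R)-2-[(1R,3R)-2,2-dimethyl-3-(3-oxobutyl)cyclopropyl]-1-methyl-3-oxocyclopentyl]-3-methylbutyl]-2,4,6-trihydroxybenzene-1,3-dicarbaldehyde | CC(=O)CC[C@@H]1[C@H]([C@H]2C(=O)CC[C@]2(C)[C@H](CC(C)C)c2c(O)c(C=O)c(O)c(C=O)c2O)C1(C)C | target

**Totals and risks**

Total step count: 17. Longest linear sequence: 13 steps (steps 5–17 from compound 7; the branch from compound 1 through steps 1–3 and 8–17 is equally long).

Steps most likely to fail:

1. Step 8. The palladium cycle may stall at transmetalation or reductive elimination, because a trisubstituted cyclopropylzinc must meet an alkenyl triflate flanked by a quaternary carbon, so that the cyclopropylzinc is merely protonated on work-up. Fallback: the cyclopropylmagnesium 14 (made as in step 8) is transferred to CeCl3 in THF at −78 °C and added to ketone 11, giving the tertiary alcohol methyl (1S)-2-{(1S,3R)-2,2-dimethyl-3-[2-(2-methyl-1,3-dioxolan-2-yl)ethyl]cyclopropyl}-2-hydroxy-1-methylcyclopentane-1-carboxylate F1. Syn-dehydration with the Burgess reagent (methyl N-(triethylammoniosulfonyl)carbamate, toluene, 60 °C) can only run into the ring, since the quaternary carbon has no hydrogen and an alkylidenecyclopropane is too strained. The route is rejoined at 16.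

2. Step 12. Facial discrimination in the capture of the benzylic cation rests on the small difference between the ring methyl and the ring CH2, so the wrong benzylic epimer may dominate; the ketal may also be attacked by the Lewis acid. Fallback: the roles of incoming and resident group are exchanged. Carbinol 21 is oxidised (Dess–Martin periodinane) to the aryl ketone [(1S)-2-{(1S,3R)-2,2-dimethyl-3-[2-(2-methyl-1,3-dioxolan-2-yl)ethyl]cyclopropyl}-1-methylcyclopent-2-en-1-yl](2,4,6-trimethoxyphenyl)methanone F2. Isobutyllithium with CeCl3 (THF, −78 °C) gives the tertiary carbinol 1-[(1S)-2-{(1S,3R)-2,2-dimethyl-3-[2-(2-methyl-1,3-dioxolan-2-yl)ethyl]cyclopropyl}-1-methylcyclopent-2-en-1-yl]-3-methyl-1-(2,4,6-trimethoxyphenyl)butan-1-ol F3. Ionic hydrogenation (Et3SiH, BF3·OEt2, CH2Cl2, −78 °C) then delivers hydride to the face that the allylsilane took before, which should invert the benzylic outcome. The route is rejoined at 23.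

3. Step 15. The second lithiation may be incomplete, or the amino alkoxide may collapse early so that butyllithium adds to the first aldehyde, giving mixtures of mono- and dialdehyde. Fallback: alcohol 25 is oxidised and equilibrated as in step 16 to (2R,3R)-2-{(1R,3R)-2,2-dimethyl-3-[2-(2-methyl-1,3-dioxolan-2-yl)ethyl]cyclopropyl}-3-methyl-3-[(1S)-3-methyl-1-(2,4,6-trimethoxyphenyl)butyl]cyclopentan-1-one F4. Rieche formylation (Cl2CHOMe, TiCl4, CH2Cl2, −78 → 0 °C, aqueous HCl work-up) introduces both formyl groups electrophilically and also removes the ketal, giving 5-[(1S)-1-[(1R,2R)-2-[(1R,3R)-2,2-dimethyl-3-(3-oxobutyl)cyclopropyl]-1-methyl-3-oxocyclopentyl]-3-methylbutyl]-2,4,6-trimethoxybenzene-1,3-dicarbaldehyde F5. Chelation-assisted cleavage of the three methoxy groups, each ortho to a formyl group, with BCl3 (CH2Cl2, −78 → 0 °C) rejoins the route at 33.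

**Further compounds**

F1 | step 8 | methyl (1S)-2-{(1S,3R)-2,2-dimethyl-3-[2-(2-methyl-1,3-dioxolan-2-yl)ethyl]cyclopropyl}-2-hydroxy-1-methylcyclopentane-1-carboxylate (either carbinol epimer) | CC3(OCCO3)CC[C@@H]1[C@H](C2(O)CCC[C@]2(C)C(=O)OC)C1(C)C
F2 | step 12 | [(1S)-2-{(1S,3R)-2,2-dimethyl-3-[2-(2-methyl-1,3-dioxolan-2-yl)ethyl]cyclopropyl}-1-methylcyclopent-2-en-1-yl](2,4,6-trimethoxyphenyl)methanone | CC3(OCCO3)CC[C@@H]1[C@H](C2=CCC[C@]2(C)C(=O)c2c(OC)cc(OC)cc2OC)C1(C)C
F3 | step 12 | 1-[(1S)-2-{(1S,3R)-2,2-dimethyl-3-[2-(2-methyl-1,3-dioxolan-2-yl)ethyl]cyclopropyl}-1-methylcyclopent-2-en-1-yl]-3-methyl-1-(2,4,6-trimethoxyphenyl)butan-1-ol (either carbinol epimer) | CC3(OCCO3)CC[C@@H]1[C@H](C2=CCC[C@]2(C)C(O)(CC(C)C)c2c(OC)cc(OC)cc2OC)C1(C)C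
F4 | step 15 | (2R,3R)-2-{(1R,3R)-2,2-dimethyl-3-[2-(2-methyl-1,3-dioxolan-2-yl)ethyl]cyclopropyl}-3-methyl-3-[(1S)-3-methyl-1-(2,4,6-trimethoxyphenyl)butyl]cyclopentan-1-one | CC3(OCCO3)CC[C@@H]1[C@H]([C@H]2C(=O)CC[C@]2(C)[C@H](CC(C)C)c2c(OC)cc(OC)cc2OC)C1(C)C
F5 | step 15 | 5-[(1S)-1-[(1R,2R)-2-[(1R,3R)-2,2-dimethyl-3-(3-oxobutyl)cyclopropyl]-1-methyl-3-oxocyclopentyl]-3-methylbutyl]-2,4,6-trimethoxybenzene-1,3-dicarbaldehyde | CC(=O)CC[C@@H]1[C@H]([C@H]2C(=O)CC[C@]2(C)[C@H](CC(C)C)c2c(OC)c(C=O)c(OC)c(C=O)c2OC)C1(C)C
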